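Each millimolar of E in these flasks is paid for in millimolars of G, and that price tells how much E a charge of G can carry.

common to all: L 20 mM; time 10 h
- south-west: G 50.0 mM
- east: G 22.0 mM
- north-east: G 33.0 mM

    L + X → L.X (k1 = 0.25 M⁻¹ h⁻¹)
    2 L → L2 (k2 = 1.1 M⁻¹ h⁻¹)
    G + X ⇌ G.X, settled at all times (K3 = 1.5 × 10⁵ M⁻¹)
    L + G → X + E (k4 = 4.4 M⁻¹ h⁻¹)

- in percentages every species weighs as the L in it: one L2 counts as two
- for a step with 2 of a species take k times the square, and two of it per event
- run time (south-west): 10 h

- part of the L that has reacted at the end, south-west
- part of the L that has reacted at the end, east
- part of the L that has reacted at the end, north-east
- what raising the concentration of G from its lowest to its highest value here does to the part of the L that has reacted (changes below 5 percentage points count as none) (it rises / no change / it falls)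

Before any reckoning, it helps to ask which numbers must be known well. The binding constant need not be: in the east flask, multiplied by the G charged, it gives 3300, far above one. An error by a factor of 10 therefore still leaves X held as G.X, and each E costs two G, one reacting and one catching the X released. The rate constant of L with X matters little as well, since the half-life of X by that step in the east flask is 140 h, longer than the 10 h run, even before binding is counted. The rate constant of L with G matters strongly: the east half-life of L by that step, 7.2 h, is shorter than the run. The pairing of L matters less but still counts, because at the start of the north-east flask L goes to E 3.3 times as fast as it pairs.

The G charge enters through a ceiling on E. The G ceiling is the E that the G charged can pay for at two G each, told as a share of the L charged: half the G charged, divided by the L charged. It is 55.0% east, 82.5% north-east and 125% south-west. G is thus the limiting reagent for E in the east flask, and the part reacted should rise with G.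

A hand figure for the east flask starts from the first loss of L per hour, which over the run gives x = 1.41. If the loss falls as the square of what remains, the part reacted is x over one plus x, or 58.5%.

The forecast gives 78.8% south-west, 55.7% east and 66.2% north-east, and says of the trend that it rises, on the ground that “each L that reacts with G effectively uses up two G”. Its east figure lies below the hand figure.

The flasks give 79.2% south-west, 56.0% east and 66.5% north-east, and from lowest to highest G it rises, by 23 percentage points. The east flask holds E at 37.1% of the L charged after 10.0 h. E divided by the ceiling is the share of G spent, which leaves 32.5% of the G free, and the reading there is 32.6%. The north-east flask left until 40 h holds E at 70.3% under its ceiling of 82.5%, which leaves 14.8% of its G, and the reading there is 15%.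

The numbers are those of an exercise; the run is a simulation.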